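## Analysis of the target

The target is a spiro[5.6] system. A seven-membered carbocycle (C1 and C2 of the trimethoxyarene ring A, then C1', C7', C8', C8, C7) is fused to ring A, and its carbon C1' is also C-4 of a 2,6-dimethoxycyclohexa-2,5-dienone (ring B, carbonyl C4'). Three contiguous stereocentres sit on the seven-membered ring: C7 (R, benzylic secondary alcohol), C8 (S, methyl) and C8' (R, methyl). The two methyl groups are trans, and the hydroxyl is trans to the C8 methyl. The spiro carbon C1' is quaternary but not stereogenic, because ring B is symmetric. The cross-conjugated dienone is sensitive to acid (dienone–phenol rearrangement by 1,2-shift of the aryl or alkyl arm), to hydride and to Lewis acidic organometallics at C4'. The C7 alcohol is benzylic to an arene with a para methoxy group and ionises easily in acid. The synthesis is hard for two reasons. First, C1' is bonded to a doubly ortho-substituted arene and belongs to a dearomatised ring that is less stable than its aromatic isomers, so reversible allyl or alkyl transfer to a phenol cannot make it. Second, three stereocentres must be set on a ring with no resident chirality. The strategy rests on C8 and C8' being neighbours opposite the arene in the seven-membered ring: a C8=C8' double bond conjugated with a C7 ketone can be closed from an allyl group on C1' and a methacryloyl group on C1, and the resulting achiral enone then receives the stereocentres one at a time.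

## Retrosynthetic reasoning

**21 ⇒ 20.** No skeletal bond is cut. The C4' carbonyl of target 21 is traced back to the dimethyl ketal 20, so that ring B is a bis(enol ether) ketal with no carbonyl during every organometallic and hydride step. The forward step has to hydrolyse one ketal without touching the C7 alcohol.

**20 ⇒ 19.** The C7–H bond is cut, leading to the trans-dimethyl ketone 19. A reagent-controlled reduction sets C7 last, next to an already fixed C8 centre, and C8 can no longer epimerise afterwards.

**19 ⇒ 18 ⇒ 16.** The C8'–CH3 bond is cut, and C8 is made epimerisable in the ketone 18. This leads to the achiral enone 16, in which the C8 methyl is already on the double bond. A catalytic enantioselective conjugate methylation has to fix C8' (the only stereocentre whose absolute sense must come from a catalyst), and C8 follows by equilibration to the trans isomer.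

**16 ⇒ 15.** The C8=C8' double bond is cut. This is the bond furthest from the hindered C1'–C2 junction, and both fragments of the cut are simple terminal alkenes: an allyl group on C1' and an isopropenyl ketone on C1 in the diene 15. Ring-closing metathesis has to close a seven-membered ring onto a 1,1-disubstituted, electron-poor alkene.

**15 ⇒ 14 ⇒ 13.** Functional group changes only. The enone of 15 comes from the allylic alcohol 14, and this from the silyl ether 13, so that the C7 oxygen is inert while C1' is built.

**13 ⇒ 11.** The C1'–C7' bond is cut. Transferring an allyl group from oxygen to the para carbon of an aromatic ring B was rejected: with both ortho positions and the para position substituted, the aromatic ether is the thermodynamic sink and the 4-allyl dienone is only a minor partner in the equilibrium. The allyl group is therefore traced back to the carbinol carbon C3' of the non-aromatic dienol 11, where it forms a 3-hydroxy-1,5-diene with the C2'=C1' double bond. An anionic [3,3] shift moves it to C1' irreversibly and leaves an enolate at C3', whose O-methylation restores the symmetric ring B.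

**11 ⇒ 9 + 10.** The C3'–allyl bond is cut, giving the linearly conjugated dienone 9 and allylmagnesium bromide 10. The forward step is a simple 1,2-addition.

**9 ⇒ 6 + 2.** The C2–C1' bond is cut. The hindered aryl carbon becomes a nucleophile (an aryllithium from bromide 6) and ring B arrives as the quinone monoketal 2, which already has all three oxygens at the final oxidation level. Addition at the carbonyl followed by acid-induced 1,3-transposition puts the arene on an sp2 carbon and moves the carbonyl to C3'. Ring B of the adduct is symmetric, so only one dienone can form.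

**6 ⇒ 5 ⇒ 3 + 4, and 2 ⇒ 1.** The C7–C8 bond is cut between the commercial aldehyde 3 and isopropenylmagnesium bromide 4, with the alcohol 5 protected as 6. The ketal 2 is the oxidative methanol adduct of the commercial phenol 1.

## Alternatives that were turned down

**Alternative 1:** Ring B is cut at C1'–C2' and C3'–C4'. In the forward direction a malonate diester A2 adds to the exocyclic enone A1, a methyl ketone whose β-carbon is C1' of a stereodefined benzocycloheptane. The ketone enolate then closes onto one ester, and loss of the spare ester gives the spiro cyclohexane-1,3-dione A3.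
- For: the quaternary carbon comes from classical carbonyl chemistry, no dearomatised ring has to be made against thermodynamics, and the three stereocentres are in place before ring B exists. On this last point it is stronger than the chosen route, which needs a late enantioselective catalytic step.
- Against: A3 has oxygen only at C3' and C5'. C4' must still be oxidised and two double bonds introduced, and the required 2,6-bis(enol ether) is not the favoured enol form of a cyclic 1,2,3-tricarbonyl system, so the methylation pattern is uncertain. The Michael addition also has to create a quaternary carbon beside a doubly ortho-substituted arene.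
- Comparison: the chosen route brings ring B in with all three oxygens at the right level and ends with one hydrolysis.

**Alternative 2:** The C1'–C7' bond is cut. The phenolate of the biaryl A4, which carries the full C7–C8–C8'–C7' chain ending in a primary mesylate, attacks through its para carbon and gives the silyl-protected target A5.
- For: one step forms the quaternary centre, the seven-membered ring and the dienone. Because the step is intramolecular and irreversible, O-alkylation is excluded by geometry and the thermodynamic problem of dearomatisation is bypassed. Only a desilylation remains. On these points it is stronger than the chosen route.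
- Against: A4 needs three contiguous stereocentres built on an open chain ortho to a hindered biaryl bond, which means a longer auxiliary- or reagent-controlled sequence. The closure is a spiro alkylation through a seven-membered transition state, less favourable than the five- and six-membered cases, and it competes with intermolecular O-alkylation.
- Comparison: the chosen route closes the ring by a mode with broad precedent for seven-membered rings and draws its stereocentres from catalysts acting on an achiral ring.

**Alternative 3:** The C1–C7 and C1'–C7' bonds are cut. Zerovalent palladium inserts into the C1–Br bond of the bromo biaryl phenol A6, the arylpalladium adds to the diene A7, and the phenol para carbon captures the allylpalladium to give the spirodienone A8.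
- For: it is the most convergent plan (two C–C bonds, the ring, the quaternary carbon and the dienone in one step from a simple biaryl) and is shorter to the skeleton than the chosen route.
- Against: capture at the nearer allyl terminus would give a five-membered spiro ring. A8 lacks the C7 oxygen and has a tetrasubstituted C8=C8' alkene. Benzylic oxidation beside that alkene and a dienone has no dependable solution, and neither has reduction of the tetrasubstituted alkene to a trans-dimethyl pair (hydrogenation gives cis, and the dienone alkenes compete).
- Comparison: the chosen route keeps the C7 oxygen throughout and uses conjugation of C8=C8' with the C7 ketone as the handle for stereocontrolled methyl delivery.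

Key step: step 9

Remarks on the chemistry:
- The binaphthol phosphoramidite with a bis(1-phenylethyl)amino group is used as the enantiomer that delivers methyl to the face of C8' that gives 8'R.
- Assumption: in the oxazaborolidine reduction the arene acts as the large substituent, so the (S)-catalyst gives the 7R alcohol.
- Assumption: the trans arrangement of the C8 and C8' methyl groups is the more stable one in ketone 19.
- Intermediates that contain the ring B bis(enol ether) ketal (13 to 20) are purified on triethylamine-deactivated silica.
- In the spiro names, positions 5, 6, 7, 8 and 9 of the benzo[7]annulene are C7, C8, C8', C7' and C1'.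

## Route

Step 1
Reactants: 1 3,4,5-trimethoxyphenol
Product: 2 3,4,4,5-tetramethoxycyclohexa-2,5-dien-1-one
Conditions: PhI(OAc)2, MeOH, 0 °C
Reagents that add atoms: methanol, CO
Why: Oxidative dearomatisation of a para-methoxyphenol to a quinone monoketal; methanol adds at the methoxy-bearing para carbon because the ortho carbons carry no donor, and the product cannot be oxidised further.

Step 2
Reactants: 3 2-bromo-3,4,5-trimethoxybenzaldehyde; 4 isopropenylmagnesium bromide
Product: 5 1-(2-bromo-3,4,5-trimethoxyphenyl)-2-methylprop-2-en-1-ol (racemic)
Conditions: THF, −78 → 0 °C; aq. NH4Cl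
Reagents that add atoms: none
Why: Grignard 1,2-addition to an aryl aldehyde; the aryl bromide is inert at this temperature, and the racemic C7 centre is removed later by oxidation.

Step 3
Reactants: 5 1-(2-bromo-3,4,5-trimethoxyphenyl)-2-methylprop-2-en-1-ol
Product: 6 {[1-(2-bromo-3,4,5-trimethoxyphenyl)-2-methylprop-2-en-1-yl]oxy}(tert-butyl)dimethylsilane (racemic)
Conditions: TBSCl, imidazole, DMF, rt
Reagents that add atoms: tert-butyldimethylsilyl chloride, CC(C)(C)[Si](C)(C)Cl
Why: Standard silylation; the silyl ether tolerates organolithium, Grignard and KH and is removed later with fluoride, without acid.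

Step 4
Reactants: 6 {[1-(2-bromo-3,4,5-trimethoxyphenyl)-2-methylprop-2-en-1-yl]oxy}(tert-butyl)dimethylsilane; 2 3,4,4,5-tetramethoxycyclohexa-2,5-dien-1-one
Product: 9 3-{6-[1-(tert-butyldimethylsilyloxy)-2-methylprop-2-en-1-yl]-2,3,4-trimethoxyphenyl}-5,6,6-trimethoxycyclohexa-2,4-dien-1-one (racemic), via aryllithium 7 (not isolated), via lithium alkoxide 8 (not isolated)
Conditions: n-BuLi, THF, −78 °C; then 2, −78 °C; then 5% aq. oxalic acid, 0 °C
Reagents that add atoms: water, O
Why: Bromine–lithium exchange gives 7, which adds 1,2 to the doubly vinylogous ester carbonyl of 2; mild acid ionises the tertiary bis-allylic carbinol from 8 and water re-enters at a methoxy-bearing terminus with loss of methanol (Stork–Danheiser 1,3-carbonyl transposition). The adduct is symmetric, so one dienone results, and its ketal, now next to a carbonyl, resists hydrolysis.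

Step 5
Reactants: 9 3-aryl-5,6,6-trimethoxycyclohexa-2,4-dien-1-one (aryl as in step 4); 10 allylmagnesium bromide
Product: 11 1-allyl-3-{6-[1-(tert-butyldimethylsilyloxy)-2-methylprop-2-en-1-yl]-2,3,4-trimethoxyphenyl}-5,6,6-trimethoxycyclohexa-2,4-dien-1-ol (mixture of diastereomers)
Conditions: THF, −78 °C; pH 7 phosphate buffer; used crude
Reagents that add atoms: none
Why: Allyl Grignard reagents add 1,2 to conjugated ketones through a six-membered transition state; this places the allyl group on C3' as part of a 3-hydroxy-1,5-diene with C2'=C1', and the new carbinol centre is lost in the next step.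

Step 6
Reactants: 11 1-allyl-3-aryl-5,6,6-trimethoxycyclohexa-2,4-dien-1-ol
Product: 13 tert-butyl({1-[2-(1-allyl-3,4,4,5-tetramethoxycyclohexa-2,5-dien-1-yl)-3,4,5-trimethoxyphenyl]-2-methylprop-2-en-1-yl}oxy)dimethylsilane (racemic), via potassium enolate 12 (not isolated)
Conditions: KH, 18-crown-6, THF, 0 °C → rt; then Me2SO4, −78 → 0 °C; aq. NH3
Reagents that add atoms: dimethyl sulfate, COS(=O)(=O)OC
Why: Anionic oxy-Cope rearrangement: the potassium alkoxide shifts the allyl group from C3' to C1' and forms enolate 12, which makes the step irreversible and builds the hindered quaternary carbon intramolecularly. The crown-complexed potassium enolate has a neopentyl α-carbon and should be O-methylated by the hard electrophile, restoring the symmetric bis(enol ether) ketal.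

Step 7
Reactants: 13 silyl ether of step 6
Product: 14 1-[2-(1-allyl-3,4,4,5-tetramethoxycyclohexa-2,5-dien-1-yl)-3,4,5-trimethoxyphenyl]-2-methylprop-2-en-1-ol (racemic)
Conditions: Bu4NF, THF, rt
Reagents that add atoms: none
Why: Fluoride desilylation under basic conditions, which the ketal and the enol ethers tolerate.

Step 8
Reactants: 14 allylic alcohol of step 7
Product: 15 1-[2-(1-allyl-3,4,4,5-tetramethoxycyclohexa-2,5-dien-1-yl)-3,4,5-trimethoxyphenyl]-2-methylprop-2-en-1-one
Conditions: Dess–Martin periodinane, NaHCO3, CH2Cl2, 0 °C → rt
Reagents that add atoms: none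
Why: Dess–Martin oxidation of a benzylic, allylic alcohol to the methacryloyl ketone; hydrogencarbonate takes up the acetic acid so that the enol ethers and the ketal are not protonated.

Step 9
Reactants: 15 1-[2-(1-allyl-3,4,4,5-tetramethoxycyclohexa-2,5-dien-1-yl)-3,4,5-trimethoxyphenyl]-2-methylprop-2-en-1-one
Product: 16 1,2,3,3',4',4',5'-heptamethoxy-6-methyl-8H-spiro[benzo[7]annulene-9,1'-cyclohexa[2,5]dien]-5-one (C7 ketone; C8(Me)=C8'H; ring B as dimethyl ketal)
Conditions: second-generation Hoveyda–Grubbs catalyst RuCl2(H2IMes)(=CH-C6H4-2-O-i-Pr) (10 mol%), 1,4-benzoquinone (20 mol%), toluene (0.002 M), 80 °C, argon stream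
Reagents that add atoms: none
Why: The catalyst initiates at the monosubstituted allyl alkene and gives a ruthenium alkylidene on C8', which adds [2+2] across the 1,1-disubstituted alkene of the methacryloyl group; the ruthenacyclobutane opens to the C8=C8' double bond and a ruthenium methylidene, which carries the chain and ends as ethylene. The closest known reaction type is ring-closing metathesis of allyl/isopropenyl ketone dienes to 2-methylcycloalk-2-enones with second-generation carbene–ruthenium catalysts. The seven-membered ring closes by intramolecular alkene metathesis with the new double bond inside the ring, and the ring size enforces the cis ring alkene. No stereocentre is formed, and C1' stays non-stereogenic because ring B is symmetric. The step needs cyclisation to beat oligomerisation and initiation at the allyl group: high dilution, the quaternary C1' and the ortho relationship of the two arms on ring A favour closure, and the electron-poor methacryloyl alkene does not homodimerise. The enol ether double bonds of ring B are trisubstituted and flank a quaternary and a ketal carbon, so they should not engage the catalyst; benzoquinone suppresses hydride-induced migration of the allyl double bond. The argon stream removes ethylene and drives the reaction.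

Step 10
Reactants: 16 spiro enone of step 9
Product: 18 (7R)-1,2,3,3',4',4',5'-heptamethoxy-6,7-dimethyl-7,8-dihydro-6H-spiro[benzo[7]annulene-9,1'-cyclohexa[2,5]dien]-5-one (8'R; mixture of C8 epimers), via dimethylaluminium enolate 17 (not isolated)
Conditions: Me3Al, copper thiophene-2-carboxylate Cu(O2C-C4H3S) (5 mol%), binaphthol N,N-bis(1-phenylethyl)phosphoramidite (10 mol%; diastereomer with the axis unlike both phenylethyl centres, enantiomer chosen for the 8'R configuration of 18), Et2O, −30 °C; MeOH, then aq. potassium sodium tartrate
Reagents that add atoms: trimethylaluminium, C[Al](C)C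
Why: Copper-catalysed enantioselective conjugate addition of a methylaluminium reagent to an α-substituted cyclic enone; the chiral phosphoramidite–copper complex selects the face of C8' (8'R), and protonation of enolate 17 gives both C8 epimers. Ether as solvent and low temperature keep the Lewis acidity too low to ionise the ketal.

Step 11
Reactants: 18 ketone of step 10 (mixture of C8 epimers)
Product: 19 (6S,7R)-1,2,3,3',4',4',5'-heptamethoxy-6,7-dimethyl-7,8-dihydro-6H-spiro[benzo[7]annulene-9,1'-cyclohexa[2,5]dien]-5-one (8S,8'R; methyl groups trans)
Conditions: DBU, toluene, rt → 40 °C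
Reagents that add atoms: none
Why: Base-mediated epimerisation through the enolate at C8, the only acidic position (C8' is untouched); the trans isomer, with both methyl groups pseudo-equatorial, should be favoured at equilibrium.

Step 12
Reactants: 19 trans-dimethyl ketone of step 11
Product: 20 (5R,6S,7R)-1,2,3,3',4',4',5'-heptamethoxy-6,7-dimethyl-5,6,7,8-tetrahydrospiro[benzo[7]annulene-9,1'-cyclohexa[2,5]dien]-5-ol (7R,8S,8'R)
Conditions: (S)-2-methyl-CBS-oxazaborolidine (0.5 equiv), catecholborane, toluene, −40 °C; MeOH, then aq. NaOH
Reagents that add atoms: none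
Why: Corey–Bakshi–Shibata reduction: the oxazaborolidine binds the ketone with the arene as the large group and delivers hydride to the face that gives 7R, with the hydroxyl trans to the C8 methyl. Catecholborane does not hydroborate the hindered enol ethers at this temperature.

Step 13
Reactants: 20 alcohol of step 12
Product: 21 (5R,6S,7R)-5-hydroxy-1,2,3,3',5'-pentamethoxy-6,7-dimethyl-5,6,7,8-tetrahydrospiro[benzo[7]annulene-9,1'-cyclohexa[2,5]dien]-4'-one (target)
Conditions: PPTS, acetone–H2O (9:1), rt
Reagents that add atoms: water, O
Why: Acid-catalysed ketal hydrolysis: loss of methanol from C4' gives an oxocarbenium ion flanked by two vinyl groups, water adds, and the second methanol leaves to give the cross-conjugated dienone. The weak acid should leave the benzylic C7 alcohol un-ionised and should not trigger a 1,2-shift in the dienone.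

## Compound list

1 | 3,4,5-trimethoxyphenol | COc1cc(O)cc(OC)c1OC | starting material
2 | 3,4,4,5-tetramethoxycyclohexa-2,5-dien-1-one | COC1=CC(=O)C=C(OC)C1(OC)OC | intermediate
3 | 2-bromo-3,4,5-trimethoxybenzaldehyde | COc1cc(C=O)c(Br)c(OC)c1OC | starting material
4 | isopropenylmagnesium bromide | C=C(C)[Mg]Br | starting material
5 | 1-(2-bromo-3,4,5-trimethoxyphenyl)-2-methylprop-2-en-1-ol (racemic) | C=C(C)C(O)c1cc(OC)c(OC)c(OC)c1Br | intermediate
6 | {[1-(2-bromo-3,4,5-trimethoxyphenyl)-2-methylprop-2-en-1-yl]oxy}(tert-butyl)dimethylsilane (racemic) | C=C(C)C(O[Si](C)(C)C(C)(C)C)c1cc(OC)c(OC)c(OC)c1Br | intermediate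
7 | {6-[1-(tert-butyldimethylsilyloxy)-2-methylprop-2-en-1-yl]-2,3,4-trimethoxyphenyl}lithium | C=C(C)C(O[Si](C)(C)C(C)(C)C)c1cc(OC)c(OC)c(OC)c1[Li] | intermediate
8 | lithium 1-aryl-3,4,4,5-tetramethoxycyclohexa-2,5-dien-1-olate (aryl as in 7) | C=C(C)C(O[Si](C)(C)C(C)(C)C)c1cc(OC)c(OC)c(OC)c1C1(O[Li])C=C(OC)C(OC)(OC)C(OC)=C1 | intermediate
9 | 3-{6-[1-(tert-butyldimethylsilyloxy)-2-methylprop-2-en-1-yl]-2,3,4-trimethoxyphenyl}-5,6,6-trimethoxycyclohexa-2,4-dien-1-one (racemic) | C=C(C)C(O[Si](C)(C)C(C)(C)C)c1cc(OC)c(OC)c(OC)c1C1=CC(=O)C(OC)(OC)C(OC)=C1 | intermediate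
10 | allylmagnesium bromide | C=CC[Mg]Br | starting material
11 | 1-allyl-3-{6-[1-(tert-butyldimethylsilyloxy)-2-methylprop-2-en-1-yl]-2,3,4-trimethoxyphenyl}-5,6,6-trimethoxycyclohexa-2,4-dien-1-ol (diastereomer mixture) | C=CCC1(O)C=C(c2c(OC)c(OC)c(OC)cc2C(O[Si](C)(C)C(C)(C)C)C(C)=C)C=C(OC)C1(OC)OC | intermediate
12 | potassium 3-allyl-3-aryl-5,6,6-trimethoxycyclohexa-1,4-dien-1-olate (aryl as in 7) | [K+].[O-]C1=CC(CC=C)(c2c(OC)c(OC)c(OC)cc2C(O[Si](C)(C)C(C)(C)C)C(C)=C)C=C(OC)C1(OC)OC | intermediate
13 | tert-butyl({1-[2-(1-allyl-3,4,4,5-tetramethoxycyclohexa-2,5-dien-1-yl)-3,4,5-trimethoxyphenyl]-2-methylprop-2-en-1-yl}oxy)dimethylsilane (racemic) | COC1=CC(CC=C)(c2c(OC)c(OC)c(OC)cc2C(O[Si](C)(C)C(C)(C)C)C(C)=C)C=C(OC)C1(OC)OC | intermediate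
14 | 1-[2-(1-allyl-3,4,4,5-tetramethoxycyclohexa-2,5-dien-1-yl)-3,4,5-trimethoxyphenyl]-2-methylprop-2-en-1-ol (racemic) | COC1=CC(CC=C)(c2c(OC)c(OC)c(OC)cc2C(O)C(C)=C)C=C(OC)C1(OC)OC | intermediate
15 | 1-[2-(1-allyl-3,4,4,5-tetramethoxycyclohexa-2,5-dien-1-yl)-3,4,5-trimethoxyphenyl]-2-methylprop-2-en-1-one | COC1=CC(CC=C)(c2c(OC)c(OC)c(OC)cc2C(=O)C(C)=C)C=C(OC)C1(OC)OC | intermediate
16 | 1,2,3,3',4',4',5'-heptamethoxy-6-methyl-8H-spiro[benzo[7]annulene-9,1'-cyclohexa[2,5]dien]-5-one | COC1=CC2(C=C(OC)C1(OC)OC)CC=C(C)C(=O)c1cc(OC)c(OC)c(OC)c12 | intermediate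
17 | dimethylaluminium enolate of 18 (8'R) | COC1=CC2(C=C(OC)C1(OC)OC)C[C@@H](C)C(C)=C(O[Al](C)C)c1cc(OC)c(OC)c(OC)c12 | intermediate
18 | (7R)-1,2,3,3',4',4',5'-heptamethoxy-6,7-dimethyl-7,8-dihydro-6H-spiro[benzo[7]annulene-9,1'-cyclohexa[2,5]dien]-5-one (C8 epimer mixture) | COC1=CC2(C=C(OC)C1(OC)OC)C[C@@H](C)C(C)C(=O)c1cc(OC)c(OC)c(OC)c12 | intermediate
19 | (6S,7R)-1,2,3,3',4',4',5'-heptamethoxy-6,7-dimethyl-7,8-dihydro-6H-spiro[benzo[7]annulene-9,1'-cyclohexa[2,5]dien]-5-one | COC1=CC2(C=C(OC)C1(OC)OC)C[C@@H](C)[C@H](C)C(=O)c1cc(OC)c(OC)c(OC)c12 | intermediate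
20 | (5R,6S,7R)-1,2,3,3',4',4',5'-heptamethoxy-6,7-dimethyl-5,6,7,8-tetrahydrospiro[benzo[7]annulene-9,1'-cyclohexa[2,5]dien]-5-ol | COC1=CC2(C=C(OC)C1(OC)OC)C[C@@H](C)[C@H](C)[C@@H](O)c1cc(OC)c(OC)c(OC)c12 | intermediate
21 | (5R,6S,7R)-5-hydroxy-1,2,3,3',5'-pentamethoxy-6,7-dimethyl-5,6,7,8-tetrahydrospiro[benzo[7]annulene-9,1'-cyclohexa[2,5]dien]-4'-one | COC1=CC2(C=C(OC)C1=O)C[C@@H](C)[C@H](C)[C@@H](O)c1cc(OC)c(OC)c(OC)c12 | target

## Step count and least certain steps

Total step count: 13. Longest linear sequence: 12 steps (steps 2 to 13, from 3); step 1 is a one-step side branch that joins in step 4.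

**Step 9 (key step).** Productive metathesis at the electron-poor, 1,1-disubstituted methacryloyl alkene may be slow, so that intermolecular coupling through the allyl groups, migration of the allyl double bond and catalyst decay take over. Fallback: set out from 14 and run the ring closure at the alcohol level, where the 1,1-disubstituted alkene is electron-rich and the free hydroxyl assists, to give the cyclic allylic alcohol F1. Oxidation of F1 with Dess–Martin periodinane and NaHCO3 returns to the route at 16.

**Step 4.** In aryllithium 7 the silyl group may migrate from oxygen to the lithiated carbon before the addition. During the acid treatment the C1' cation may be captured by the neighbouring silyloxy oxygen, or ketal hydrolysis to a para-quinol may compete with the transposition. Fallback: set out from 6 and convert it by lithium–bromine exchange and borylation with 2-isopropoxy-4,4,5,5-tetramethyl-1,3,2-dioxaborolane into the aryl pinacol boronate F2. Suzuki–Miyaura coupling of F2 with commercial 5-bromo-2,3-dimethoxyphenol (Pd(OAc)2, SPhos, K3PO4) gives the biaryl phenol F3. Oxidation of F3 with PhI(OAc)2 in methanol adds methanol at the methoxy-bearing ortho carbon and returns to the route at 9.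

**Step 6.** The hindered potassium alkoxide may fragment by loss of an allyl anion instead of rearranging, and the enolate may be methylated on carbon. Fallback: set out from 9 and add the allyl group 1,4 with an allylcopper reagent (allylmagnesium bromide, CuBr·SMe2, Me3SiCl, THF, −78 °C) to give the ketone F4. Separate O-methylation of its enolate (KN(SiMe3)2, Me2SO4, DMPU) returns to the route at 13.

**Step 10.** Facial discrimination at the hindered α-methyl enone may be low, and the Lewis acidic aluminium reagent may ionise the ketal. Fallback: set out from 16, add Me2CuLi with Me3SiCl and equilibrate with DBU to the racemic trans ketone F5. The oxazaborolidine reduction of step 12 then turns the two enantiomers into two diastereomeric alcohols, 20 and the (5R,6R,7S) alcohol F6, which are separated by chromatography. The route is rejoined at 20.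

**Step 12.** The reagent-preferred face may be opposed by the substrate, since hydride has to arrive syn to the C8 methyl, so that diastereoselectivity erodes or the hindered ketone reacts slowly. Fallback: set out from 19 and reduce with LiBH(s-Bu)3, which should add hydride anti to the C8 methyl and give the 7-epimeric alcohol F7. Mitsunobu inversion with 4-nitrobenzoic acid gives the ester F8, and methanolysis (K2CO3, MeOH) returns to the route at 20.

**Step 13.** Protonation of the enol ethers may compete with ketal ionisation and lead to partial loss of a ring B methyl ether, and longer acid exposure invites ionisation at C7. Fallback: set out from 20, complete the hydrolysis and treat the crude product, which then contains the enol F9, with Me3SiCHN2 in methanol. The acidic enol is re-methylated and the benzylic alcohol is not, giving 21.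

## Further compounds

F1 | step 9 | 1,2,3,3',4',4',5'-heptamethoxy-6-methyl-5,8-dihydrospiro[benzo[7]annulene-9,1'-cyclohexa[2,5]dien]-5-ol (racemic) | COC1=CC2(C=C(OC)C1(OC)OC)CC=C(C)C(O)c1cc(OC)c(OC)c(OC)c12
F2 | step 4 | tert-butyldimethyl({2-methyl-1-[3,4,5-trimethoxy-2-(4,4,5,5-tetramethyl-1,3,2-dioxaborolan-2-yl)phenyl]prop-2-en-1-yl}oxy)silane (racemic) | C=C(C)C(O[Si](C)(C)C(C)(C)C)c1cc(OC)c(OC)c(OC)c1B1OC(C)(C)C(C)(C)O1
F3 | step 4 | 5-{6-[1-(tert-butyldimethylsilyloxy)-2-methylprop-2-en-1-yl]-2,3,4-trimethoxyphenyl}-2,3-dimethoxyphenol (racemic) | C=C(C)C(O[Si](C)(C)C(C)(C)C)c1cc(OC)c(OC)c(OC)c1-c1cc(O)c(OC)c(OC)c1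
F4 | step 6 | 5-allyl-5-{6-[1-(tert-butyldimethylsilyloxy)-2-methylprop-2-en-1-yl]-2,3,4-trimethoxyphenyl}-2,2,3-trimethoxycyclohex-3-en-1-one (diastereomer mixture) | C=CCC1(c2c(OC)c(OC)c(OC)cc2C(O[Si](C)(C)C(C)(C)C)C(C)=C)CC(=O)C(OC)(OC)C(OC)=C1
F5 | step 10 | racemic trans-1,2,3,3',4',4',5'-heptamethoxy-6,7-dimethyl-7,8-dihydro-6H-spiro[benzo[7]annulene-9,1'-cyclohexa[2,5]dien]-5-one (one enantiomer drawn) | COC1=CC2(C=C(OC)C1(OC)OC)C[C@@H](C)[C@H](C)C(=O)c1cc(OC)c(OC)c(OC)c12
F6 | step 10 | (5R,6R,7S)-1,2,3,3',4',4',5'-heptamethoxy-6,7-dimethyl-5,6,7,8-tetrahydrospiro[benzo[7]annulene-9,1'-cyclohexa[2,5]dien]-5-ol | COC1=CC2(C=C(OC)C1(OC)OC)C[C@H](C)[C@@H](C)[C@@H](O)c1cc(OC)c(OC)c(OC)c12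
F7 | step 12 | (5S,6S,7R)-1,2,3,3',4',4',5'-heptamethoxy-6,7-dimethyl-5,6,7,8-tetrahydrospiro[benzo[7]annulene-9,1'-cyclohexa[2,5]dien]-5-ol | COC1=CC2(C=C(OC)C1(OC)OC)C[C@@H](C)[C@H](C)[C@H](O)c1cc(OC)c(OC)c(OC)c12
F8 | step 12 | (5R,6S,7R)-1,2,3,3',4',4',5'-heptamethoxy-6,7-dimethyl-5,6,7,8-tetrahydrospiro[benzo[7]annulene-9,1'-cyclohexa[2,5]dien]-5-yl 4-nitrobenzoate | COC1=CC2(C=C(OC)C1(OC)OC)C[C@@H](C)[C@H](C)[C@@H](OC(=O)c3ccc(cc3)[N+](=O)[O-])c1cc(OC)c(OC)c(OC)c12
F9 | step 13 | (5R,6S,7R)-3',5-dihydroxy-1,2,3,5'-tetramethoxy-6,7-dimethyl-5,6,7,8-tetrahydrospiro[benzo[7]annulene-9,1'-cyclohexa[2,5]dien]-4'-one | COC1=CC2(C=C(O)C1=O)C[C@@H](C)[C@H](C)[C@@H](O)c1cc(OC)c(OC)c(OC)c12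
A1 | alternative 1 | 1-[(5R,6S,7R)-5-(tert-butyldimethylsilyloxy)-1,2,3-trimethoxy-6,7-dimethyl-5,6,7,8-tetrahydro-9H-benzo[7]annulen-9-ylidene]propan-2-one | CC(=O)C=C1C[C@@H](C)[C@H](C)[C@@H](O[Si](C)(C)C(C)(C)C)c2cc(OC)c(OC)c(OC)c12
A2 | alternative 1 | dimethyl malonate | COC(=O)CC(=O)OC
A3 | alternative 1 | spiro cyclohexane-1,3-dione with C3' and C5' carbonyls, O7 silyl ether | O=C1CC(=O)CC2(C1)C[C@@H](C)[C@H](C)[C@@H](O[Si](C)(C)C(C)(C)C)c1cc(OC)c(OC)c(OC)c12
A4 | alternative 2 | 4-(tert-butyldimethylsilyloxy)-4-[2-(4-hydroxy-3,5-dimethoxyphenyl)-3,4,5-trimethoxyphenyl]-2,3-dimethylbutyl methanesulfonate (stereocentres as in the target) | CS(=O)(=O)OC[C@@H](C)[C@H](C)[C@@H](O[Si](C)(C)C(C)(C)C)c1cc(OC)c(OC)c(OC)c1-c1cc(OC)c(O)c(OC)c1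
A5 | alternative 2 | O7-tert-butyldimethylsilyl ether of the target | COC1=CC2(C=C(OC)C1=O)C[C@@H](C)[C@H](C)[C@@H](O[Si](C)(C)C(C)(C)C)c1cc(OC)c(OC)c(OC)c12
A6 | alternative 3 | 4-(6-bromo-2,3,4-trimethoxyphenyl)-2,6-dimethoxyphenol | COc1cc(cc(OC)c1O)-c1c(Br)cc(OC)c(OC)c1OC
A7 | alternative 3 | 2,3-dimethylbuta-1,3-diene | CC(=C)C(C)=C
A8 | alternative 3 | 7-deoxy spirodienone with a tetrasubstituted C8=C8' double bond | COC1=CC2(C=C(OC)C1=O)CC(C)=C(C)Cc1cc(OC)c(OC)c(OC)c12
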